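**Retrosynthetic overview**

- Feature: in target 16 the acetoxy oxygen, side-chain C2′ and C1′, quinone C6 and quinone C1 (the carbonyl carbon flanked by the methoxy-bearing C2 and the alkyl-bearing C6) map onto O1–C2–C3–C3a–C7a of a 2-substituted 2,3-dihydrobenzofuran. With a 5-OMe para to O1, that arene is a masked p-quinone.
- 16 ⇐ acetylation of hydroxyquinone 15 ⇐ Ce(IV) oxidative opening of (R)-5,7-dimethoxy-2-tridecyl-2,3-dihydrobenzofuran 14 (C7a–O1 broken, C2–O1 kept).
- 14 ⇐ diimide reduction and cross-metathesis with 1-tridecene from (S)-2-vinyl-dihydrobenzofuran 11.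
- 11 ⇐ Pd-catalysed asymmetric intramolecular allylic etherification of phenol carbonate 10. This forms O1–C2, the only stereocentre and the only ring made in the route (the quinone ring is the original benzene ring).
- 10 ⇐ cross-metathesis of 2-allyl-4,6-dimethoxyphenol 7 with bis-carbonate 9; 7 ⇐ Claisen rearrangement of the allyl ether of 2,4-dimethoxyphenol ⇐ Baeyer–Villiger oxidation of 2,4-dimethoxybenzaldehyde.

Key step: step 6

The enantiomer of the DACH-phenyl Trost ligand that delivers the (S)-ether 11 is used in step 6; the sense is to be confirmed on the first batch.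

**Route**

Step 1
Reactants: 1 2,4-dimethoxybenzaldehyde
Product: 3 2,4-dimethoxyphenol, via 2,4-dimethoxyphenyl formate 2 (not isolated)
Conditions: mCPBA (1.1 equiv), CH2Cl2, 0 °C→rt; then MeOH, Et3N, rt
Reagents that add atoms: mCPBA, OOC(=O)c1cccc(Cl)c1
Why: Baeyer–Villiger oxidation of an electron-rich benzaldehyde should proceed with aryl migration to the formate (a Dakin-type outcome), which mild base in methanol transesterifies to the phenol.

Step 2
Reactants: 3 2,4-dimethoxyphenol; 4 allyl bromide
Product: 5 1-(allyloxy)-2,4-dimethoxybenzene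
Conditions: K2CO3, acetone, reflux
Reagents that add atoms: none
Why: Williamson ether synthesis; the phenoxide should alkylate cleanly on oxygen with the reactive allylic bromide in a polar aprotic solvent.

Step 3
Reactants: 5 1-(allyloxy)-2,4-dimethoxybenzene
Product: 7 2-allyl-4,6-dimethoxyphenol, via 6-allyl-2,4-dimethoxycyclohexa-2,4-dien-1-one 6 (not isolated)
Conditions: PhNEt2, 200 °C, Ar
Reagents that add atoms: none
Why: Aromatic Claisen rearrangement; the [3,3] shift should deliver the allyl group to the only unsubstituted ortho carbon, and the dienone then tautomerises to the phenol.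

Step 4
Reactants: 8 (Z)-but-2-ene-1,4-diol
Product: 9 (Z)-but-2-ene-1,4-diyl dimethyl bis(carbonate)
Conditions: ClCO2Me (2.5 equiv), pyridine, CH2Cl2, 0 °C→rt
Reagents that add atoms: methyl chloroformate, COC(Cl)=O
Why: Acylation of both primary alcohols with a chloroformate under pyridine should give the symmetrical bis-carbonate used as the metathesis partner.

Step 5
Reactants: 7 2-allyl-4,6-dimethoxyphenol; 9 (Z)-but-2-ene-1,4-diyl dimethyl bis(carbonate)
Product: 10 (E)-4-(2-hydroxy-3,5-dimethoxyphenyl)but-2-en-1-yl methyl carbonate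
Conditions: Grubbs II (5 mol%), 9 (3 equiv), CH2Cl2, 40 °C, Ar
Reagents that add atoms: none
Why: Olefin cross-metathesis of a terminal allylarene with an excess of a symmetrical internal allylic carbonate should tolerate the free phenol and give mainly the E alkene; any Z isomer is carried on because step 6 is stereoconvergent.

Step 6
Reactants: 10 (E)-4-(2-hydroxy-3,5-dimethoxyphenyl)but-2-en-1-yl methyl carbonate
Product: 11 (S)-5,7-dimethoxy-2-vinyl-2,3-dihydrobenzofuran
Conditions: Pd2(dba)3·CHCl3 (2 mol%), DACH-phenyl Trost ligand (6 mol%, as whichever enantiomer delivers (S)-11), AcOH (1 equiv), CH2Cl2, rt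
Reagents that add atoms: none
Why: The Pd(0)–diphosphine complex ionises the allylic carbonate of 10 with loss of CO2 and methoxide to a cationic π-allylpalladium complex, and the base so formed (methoxide, buffered as acetate) frees the phenoxide. The diastereomeric π-allyl complexes should exchange the palladium face by π–σ–π isomerisation through the unsubstituted CH2 terminus faster than the ring closes, so both alkene geometries of 10 and both faces of ionisation drain into one product. The phenoxide oxygen then attacks the internal allyl carbon anti to palladium in a 5-exo closure that forms the O1–C2 bond and the dihydrofuran ring and leaves the vinyl group outside the ring. The closest known reaction type is the Trost asymmetric allylic alkylation with phenol nucleophiles in its intramolecular form, which gives 2-vinylchromans and 2-alkenyl-2,3-dihydrobenzofurans. The C2 stereocentre is set in this C–O bond formation by the chiral pocket of the diphosphine, which favours attack on one of the equilibrating complexes. The step needs 5-exo over 7-endo closure, which the one-carbon tether between the arene and the allyl unit secures, and it needs the product ether not to re-ionise, which the electron-rich and therefore poorly leaving aryloxide helps.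

Step 7
Reactants: 11 (S)-5,7-dimethoxy-2-vinyl-2,3-dihydrobenzofuran; 12 1-tridecene
Product: 13 (S,E)-5,7-dimethoxy-2-(tridec-1-en-1-yl)-2,3-dihydrobenzofuran
Conditions: Hoveyda–Grubbs II (5 mol%), 12 (4 equiv), CH2Cl2, 40 °C
Reagents that add atoms: none
Why: Olefin cross-metathesis; the branched allylic ether alkene of 11 homodimerises slowly, so an excess of the unhindered terminal alkene 12 should drive the cross product without touching C2.

Step 8
Reactants: 13 (S,E)-5,7-dimethoxy-2-(tridec-1-en-1-yl)-2,3-dihydrobenzofuran
Product: 14 (R)-5,7-dimethoxy-2-tridecyl-2,3-dihydrobenzofuran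
Conditions: TsNHNH2 (excess), NaOAc, DME/H2O, reflux
Reagents that add atoms: none
Why: Diimide reduction transfers H2 to the disubstituted alkene in a concerted way and should avoid the hydrogenolysis of the allylic C2–O bond that H2/Pd could cause; C2 is untouched and only its descriptor changes from S to R because the saturated chain now ranks below CH2Ar.

Step 9
Reactants: 14 (R)-5,7-dimethoxy-2-tridecyl-2,3-dihydrobenzofuran
Product: 15 (R)-2-(2-hydroxypentadecyl)-6-methoxy-1,4-benzoquinone
Conditions: CAN (2.5 equiv), MeCN/H2O, 0 °C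
Reagents that add atoms: water, O
Why: Cerium(IV) oxidative dealkylation of a hydroquinone diether; water should add at C5 (methanol leaves) and at C7a (the ring oxygen leaves the arene but stays on C2), so the p-quinone forms with the 7-OMe retained and the carbinol configuration unchanged, as in the chromanol-to-hydroxyalkylquinone opening of tocopherol.

Step 10
Reactants: 15 (R)-2-(2-hydroxypentadecyl)-6-methoxy-1,4-benzoquinone
Product: 16 (R)-1-(5-methoxy-3,6-dioxocyclohexa-1,4-dien-1-yl)pentadecan-2-yl acetate
Conditions: Ac2O, pyridine, CH2Cl2, 0 °C→rt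
Reagents that add atoms: acetic anhydride, CC(=O)OC(C)=O
Why: Acylation of the secondary alcohol with acetic anhydride under a weak amine base at low temperature (no DMAP) should spare the methoxyquinone and proceeds with retention at the carbinol carbon.

**Compound list**

1 | 2,4-dimethoxybenzaldehyde | COc1ccc(C=O)c(OC)c1 | starting material
2 | 2,4-dimethoxyphenyl formate | COc1ccc(OC=O)c(OC)c1 | intermediate
3 | 2,4-dimethoxyphenol | COc1ccc(O)c(OC)c1 | intermediate
4 | allyl bromide | C=CCBr | starting material
5 | 1-(allyloxy)-2,4-dimethoxybenzene | C=CCOc1ccc(OC)cc1OC | intermediate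
6 | 6-allyl-2,4-dimethoxycyclohexa-2,4-dien-1-one (racemic) | O=C1C(OC)=CC(OC)=CC1CC=C | intermediate
7 | 2-allyl-4,6-dimethoxyphenol | C=CCc1cc(OC)cc(OC)c1O | intermediate
8 | (Z)-but-2-ene-1,4-diol | OC/C=C\CO | starting material
9 | (Z)-but-2-ene-1,4-diyl dimethyl bis(carbonate) | COC(=O)OC/C=C\COC(=O)OC | intermediate
10 | (E)-4-(2-hydroxy-3,5-dimethoxyphenyl)but-2-en-1-yl methyl carbonate | COC(=O)OC/C=C/Cc1cc(OC)cc(OC)c1O | intermediate
11 | (S)-5,7-dimethoxy-2-vinyl-2,3-dihydrobenzofuran | C=C[C@@H]1Cc2cc(OC)cc(OC)c2O1 | intermediate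
12 | 1-tridecene | C=CCCCCCCCCCCC | starting material
13 | (S,E)-5,7-dimethoxy-2-(tridec-1-en-1-yl)-2,3-dihydrobenzofuran | CCCCCCCCCCC/C=C/[C@@H]1Cc2cc(OC)cc(OC)c2O1 | intermediate
14 | (R)-5,7-dimethoxy-2-tridecyl-2,3-dihydrobenzofuran | CCCCCCCCCCCCC[C@@H]1Cc2cc(OC)cc(OC)c2O1 | intermediate
15 | (R)-2-(2-hydroxypentadecyl)-6-methoxy-1,4-benzoquinone | CCCCCCCCCCCCC[C@H](CC1=CC(=O)C=C(OC)C1=O)O | intermediate
16 | (R)-1-(5-methoxy-3,6-dioxocyclohexa-1,4-dien-1-yl)pentadecan-2-yl acetate | CCCCCCCCCCCCC[C@H](CC1=CC(=O)C=C(OC)C1=O)OC(C)=O | target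

**Step count**

Total steps: 10. Longest linear sequence: 9 steps (steps 1, 2, 3, 5, 6, 7, 8, 9, 10 from 2,4-dimethoxybenzaldehyde); step 4 is a one-step side branch.

**Steps most likely to fail, with fallbacks**

Step 6 (key step).
- What may go wrong: facial discrimination may be poor if ring closure outruns π–σ–π equilibration. The product allyl aryl ether may be re-ionised by Pd(0), eroding the enantiomeric purity. β-Hydride loss from the π-allyl complex may lead to a 1-arylbutadiene.
- Fallback: it sets out from 7 and comes back to the route at 14, so steps 5–8 are bypassed. The phenol of 7 would be benzylated (BnBr, K2CO3, DMF) to 1-allyl-2-(benzyloxy)-3,5-dimethoxybenzene F1. The terminal alkene would be epoxidised (mCPBA, NaHCO3, CH2Cl2, 0 °C) to racemic 2-[2-(benzyloxy)-3,5-dimethoxybenzyl]oxirane F2. Jacobsen hydrolytic kinetic resolution (salen–Co(III) acetate, 0.55 equiv water, catalyst enantiomer chosen so that the R epoxide survives) would give (R)-2-[2-(benzyloxy)-3,5-dimethoxybenzyl]oxirane F3. Copper-catalysed opening at the terminal carbon with dodecylmagnesium bromide (CuI cat., THF, −30 °C) would give (S)-1-[2-(benzyloxy)-3,5-dimethoxyphenyl]pentadecan-2-ol F4. Hydrogenolysis (H2, Pd/C, EtOAc) would give (S)-2-(2-hydroxypentadecyl)-4,6-dimethoxyphenol F5. Mitsunobu cyclisation (PPh3, DIAD, THF, 0 °C) would close the dihydrofuran ring with inversion at the carbinol carbon to give 14, and steps 9 and 10 follow unchanged.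

Step 9 (cerium(IV) opening).
- What may go wrong: the arene radical cation may couple to biaryls or be over-oxidised. Loss of the C7 methyl instead of the C5 methyl would lead to an ortho-quinone. The ring may open incompletely, leaving a cyclic hemiketal.
- Fallback: it sets out from 14 and comes back at 15. Anodic oxidation in methanol (Pt anode, KOH/MeOH, 0 °C, constant current) would give the quinone bis-ketal (2R)-5,5,7,7a-tetramethoxy-2-tridecyl-2,3,5,7a-tetrahydrobenzofuran F6 as a mixture at C7a. Hydrolysis with dilute aqueous acid (1 M HCl, acetone, 0 °C) would then unmask both carbonyl groups, release the C2 hydroxyl and give 15.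

Step 7 (cross-metathesis on the allylic ether).
- What may go wrong: metathesis at the branched allylic ether alkene may be slow, so that homodimerisation of 12 dominates. Ruthenium hydride species may migrate the double bond toward the ring oxygen, with loss of material.
- Fallback: it sets out from 11 and comes back at 14, bypassing 13 and step 8. Hydroboration–oxidation (9-BBN, THF; then NaBO3·4H2O) would give (S)-2-(5,7-dimethoxy-2,3-dihydrobenzofuran-2-yl)ethanol F7. Tosylation (TsCl, pyridine, CH2Cl2, 0 °C) would give (S)-2-(5,7-dimethoxy-2,3-dihydrobenzofuran-2-yl)ethyl 4-methylbenzenesulfonate F8. Copper-catalysed coupling with undecylmagnesium bromide (Li2CuCl4 cat., THF, −20 °C) would complete the tridecyl chain and give 14.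

**Further compounds**

F1 | step 6 | 1-allyl-2-(benzyloxy)-3,5-dimethoxybenzene | C=CCc1cc(OC)cc(OC)c1OCc1ccccc1
F2 | step 6 | rac-2-[2-(benzyloxy)-3,5-dimethoxybenzyl]oxirane | C1OC1Cc1cc(OC)cc(OC)c1OCc1ccccc1
F3 | step 6 | (R)-2-[2-(benzyloxy)-3,5-dimethoxybenzyl]oxirane | C1[C@@H](Cc2cc(OC)cc(OC)c2OCc2ccccc2)O1
F4 | step 6 | (S)-1-[2-(benzyloxy)-3,5-dimethoxyphenyl]pentadecan-2-ol | CCCCCCCCCCCCC[C@H](O)Cc1cc(OC)cc(OC)c1OCc1ccccc1
F5 | step 6 | (S)-2-(2-hydroxypentadecyl)-4,6-dimethoxyphenol | CCCCCCCCCCCCC[C@H](O)Cc1cc(OC)cc(OC)c1O
F6 | step 9 | (2R)-5,5,7,7a-tetramethoxy-2-tridecyl-2,3,5,7a-tetrahydrobenzofuran | CCCCCCCCCCCCC[C@@H]1CC2=CC(OC)(OC)C=C(OC)C2(OC)O1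
F7 | step 7 | (S)-2-(5,7-dimethoxy-2,3-dihydrobenzofuran-2-yl)ethanol | OCC[C@@H]1Cc2cc(OC)cc(OC)c2O1
F8 | step 7 | (S)-2-(5,7-dimethoxy-2,3-dihydrobenzofuran-2-yl)ethyl 4-methylbenzenesulfonate | Cc1ccc(cc1)S(=O)(=O)OCC[C@@H]1Cc2cc(OC)cc(OC)c2O1
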